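**Retrosynthetic overview**

1. The C19 ester is made last from diol 20 and (E)-4-acetoxycinnamic acid. The diene comes from a C9 vinyl group by hydroboration and B-alkyl Suzuki coupling (C12–C13). The 8α-OH/8β-CH3 pair comes from a C8 exocyclic methylene through its α-epoxide and hydride.
2. All of this derives from bicyclic β-keto ester 10 (C8 ketone; the ester carbon on C9 is C11). Ring B of 10 is cut at C6–C7 and C9–C10: a one-flask formal [3+3] union of ring A allylic acetate 6 with the bis(silyl enol ether) of methyl acetoacetate, 8.
3. Enabling feature: in ring B the carbinol carbon C8 sits between C7 and C9 (an acetone 1,3-dinucleophile pattern). In ring A, C6–C5–C10 is an allyl cation whose C5=C10 alkene can be re-protonated to a C10 cation (a 1,3-dielectrophile). The C4 ester (the future C19) steers the face of attack.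
4. Ring A is bought as methyl 2-oxocyclohexane-1-carboxylate. C4 is set by asymmetric methylation and is the only stereocentre that enters the key step, which sets C5, C9 and C10; C8 follows by substrate control.
5. Ring order: ring A (preformed), then ring B (key step).

Key step: step 7

Remark: atom labels C1–C20 are those of the labdane skeleton of the target (C17 on C8, C18/C19 on C4, C20 on C10, C11–C16 side chain) and are used for all intermediates.

**Step 1**
Reactants: 1 methyl 2-oxocyclohexane-1-carboxylate
Product: 2 methyl (S)-1-methyl-2-oxocyclohexane-1-carboxylate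
Conditions: MeI, Cs2CO3, chiral N-spiro binaphthyl quaternary ammonium bromide (2 mol %), toluene, −20 °C
Reagents that add atoms: iodomethane, CI
Why: Asymmetric phase-transfer alkylation of a cyclic β-keto ester: the chiral ammonium cation pairs with the enolate and blocks one face, so C-methylation should set the quaternary C4 centre as (S) when the appropriate catalyst antipode is used.

**Step 2**
Reactants: 2 methyl (S)-1-methyl-2-oxocyclohexane-1-carboxylate
Product: 3 methyl (1S,3RS)-1,3-dimethyl-2-oxocyclohexane-1-carboxylate
Conditions: LiN(iPr)2, THF, −78 °C; MeI, −78 → 0 °C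
Reagents that add atoms: iodomethane, CI
Why: Kinetic enolate alkylation at the only enolisable α-position (the future C10), whose configuration is left uncontrolled because this carbon becomes sp2 in step 3.

**Step 3**
Reactants: 3 methyl (1S,3RS)-1,3-dimethyl-2-oxocyclohexane-1-carboxylate
Product: 4 methyl (S)-1,3-dimethyl-2-{[(trifluoromethyl)sulfonyl]oxy}cyclohex-2-ene-1-carboxylate
Conditions: KN(SiMe3)2, THF, −78 → 0 °C; PhNTf2
Reagents that add atoms: N-phenylbis(trifluoromethanesulfonimide), O=S(=O)(N(c1ccccc1)S(=O)(=O)C(F)(F)F)C(F)(F)F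
Why: Enol triflate formation from the only possible (fully substituted) enolate, so the position of the C5=C10 alkene is unambiguous and no stereocentre is made.

**Step 4**
Reactants: 4 methyl (S)-1,3-dimethyl-2-{[(trifluoromethyl)sulfonyl]oxy}cyclohex-2-ene-1-carboxylate
Product: 5 methyl (S)-2-(hydroxymethyl)-1,3-dimethylcyclohex-2-ene-1-carboxylate
Conditions: Bu3SnCH2OH, Pd(PPh3)4 (5 mol %), LiCl, 1,4-dioxane, 100 °C
Reagents that add atoms: (tributylstannyl)methanol, CCCC[Sn](CCCC)(CCCC)CO
Why: Stille cross-coupling of the enol triflate with a hydroxymethyl stannane (selective transfer of the CH2OH group) puts C6 on C5 at the alcohol oxidation level without touching C4.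

**Step 5**
Reactants: 5 methyl (S)-2-(hydroxymethyl)-1,3-dimethylcyclohex-2-ene-1-carboxylate
Product: 6 methyl (S)-2-(acetoxymethyl)-1,3-dimethylcyclohex-2-ene-1-carboxylate
Conditions: Ac2O, pyridine, DMAP (cat.), CH2Cl2, 0 °C
Reagents that add atoms: acetic anhydride, CC(=O)OC(C)=O
Why: Acetylation of the primary allylic alcohol, done at once so that lactonisation onto the C19 ester cannot compete, makes C6 an ionisable allylic centre; no stereocentre is formed.

**Step 6**
Reactants: 7 methyl 3-(trimethylsilyloxy)but-2-enoate
Product: 8 1-methoxy-1,3-bis(trimethylsilyloxy)buta-1,3-diene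
Conditions: LiN(iPr)2, THF, −78 °C; Me3SiCl
Reagents that add atoms: chlorotrimethylsilane, C[Si](C)(C)Cl
Why: Deprotonation at the γ-methyl group of the silyl enol ether and O-silylation of the resulting ester dienolate give the 1,3-bis(silyl enol ether), a C7/C9 double nucleophile; no stereocentre is formed.

**Step 7**
Reactants: 6 methyl (S)-2-(acetoxymethyl)-1,3-dimethylcyclohex-2-ene-1-carboxylate; 8 1-methoxy-1,3-bis(trimethylsilyloxy)buta-1,3-diene
Product: 10 dimethyl 8-oxo-12,13,14,15,16,17-hexanorlabdane-11,19-dioate (trans-decalin; 4α-CH3, 4β-CO2Me, 5α-H, 9β-CO2Me, 10β-CH3), via uncyclised keto diester 9 (not isolated)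
Conditions: SnCl4 (2.5 equiv), CH2Cl2, −78 °C, 1 h; then H2O (1 equiv, as wet CH2Cl2), −78 → 23 °C, 12 h
Reagents that add atoms: none
Why: Proposed new method: SnCl4 ionises the allylic acetate of 6 to the ring A allyl cation (C6–C5–C10), which the terminal carbon of 8 captures at the unhindered primary terminus C6 (bond C6–C7, a vinylogous Mukaiyama-type SN1 alkylation) to give 9 as its tin chelate; protonation of the tetrasubstituted C5=C10 alkene at C5 then gives the tertiary C10 cation, which the β-keto ester enol carbon C9 attacks (bond C9–C10). The closest known reaction types are the Lewis-acid γ-alkylation of 1,3-bis(silyl enol ethers) by stabilised carbocations and the SnCl4-promoted cyclisation of 2-(cyclohexenyl)ethyl β-keto esters to trans-fused 2-oxodecalin-1-carboxylates (a β-keto ester-terminated cation–olefin cyclisation); only their merger in one flask is new, and it is reasonable because both use the same Lewis acid and the product of the first is the substrate of the second. Ring B closes in the 6-(enol-endo) mode onto the C10 cation through a chair transition state. C5 (H α) and C10 (CH3 β) arise from addition of H and C9 across C5=C10 in that chair, which gives the trans ring fusion, and C9 ends with its ester equatorial (β) because it stays epimerisable in the β-keto ester. Relative to the one stereocentre carried in (C4), C9 must enter C10 on the face away from the C4 ester: reversible protonation at C5 lets the two diastereomeric chairs compete, and the chair with the CO2Me group axial should win because its carbonyl oxygen can bridge the β lobe of the C10 cation (five-membered dioxolenium-type participation) and an ester is the smaller syn-axial partner for the C10 methyl, so that C19 and C20 end cis-diaxial as in the target. Regioselectivity (C6 over C10 in the first bond, terminal over central carbon of 8) should follow from the hindrance of the tertiary terminus and from the known γ-preference of such dienes.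

**Step 8**
Reactants: 10 dimethyl 8-oxo-12,13,14,15,16,17-hexanorlabdane-11,19-dioate
Product: 11 dimethyl 12,13,14,15,16-pentanorlabd-8(17)-ene-11,19-dioate
Conditions: Zn, CH2Br2, TiCl4, THF/CH2Cl2, 0 → 23 °C
Reagents that add atoms: dibromomethane, BrCBr
Why: Takai–Lombardo methylenation: the non-basic zinc/titanium methylene reagent tolerates the acidic C9–H and both esters and converts the hindered C8 ketone into the exocyclic C8=C17 alkene, C9 keeping its equatorial (β) ester.

**Step 9**
Reactants: 11 dimethyl 12,13,14,15,16-pentanorlabd-8(17)-ene-11,19-dioate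
Product: 12 methyl 11-hydroxy-12,13,14,15,16-pentanorlabd-8(17)-en-19-oate
Conditions: iBu2AlH (2.2 equiv), CH2Cl2, −78 °C
Reagents that add atoms: none
Why: Hydride reduction of the equatorial C11 ester at low temperature, chemoselective because the axial neopentyl C19 ester is shielded by the syn-axial C10 methyl group; no stereocentre is formed.

**Step 10**
Reactants: 12 methyl 11-hydroxy-12,13,14,15,16-pentanorlabd-8(17)-en-19-oate
Product: 13 methyl 11-oxo-12,13,14,15,16-pentanorlabd-8(17)-en-19-oate
Conditions: Dess–Martin periodinane, pyridine, CH2Cl2, 0 °C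
Reagents that add atoms: none
Why: Dess–Martin oxidation under buffered, non-epimerising conditions gives the β,γ-unsaturated aldehyde, which is used at once; the equatorial C9 configuration is also the thermodynamically preferred one.

**Step 11**
Reactants: 13 methyl 11-oxo-12,13,14,15,16-pentanorlabd-8(17)-en-19-oate
Product: 14 methyl 13,14,15,16-tetranorlabda-8(17),11-dien-19-oate
Conditions: Ph3PCH3Br, KN(SiMe3)2, THF, 0 °C; then 13, −78 → 0 °C
Reagents that add atoms: methyltriphenylphosphonium bromide, C[P+](c1ccccc1)(c1ccccc1)c1ccccc1.[Br-]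
Why: Wittig methylenation of the aldehyde at low temperature converts C11 into the vinyl group (C11=C12) faster than the ylide can enolise C9, whose equatorial configuration is in any case the stable one.

**Step 12**
Reactants: 14 methyl 13,14,15,16-tetranorlabda-8(17),11-dien-19-oate
Product: 15 methyl 8α,17-epoxy-13,14,15,16-tetranorlabd-11-en-19-oate
Conditions: mCPBA, CH2Cl2, 0 °C
Reagents that add atoms: 3-chloroperoxybenzoic acid, OOC(=O)c1cccc(Cl)c1
Why: Prilezhaev epoxidation: the 1,1-disubstituted C8=C17 alkene is far more nucleophilic than the monosubstituted vinyl group, and the peracid approaches from the α face because the β face is blocked by the syn-axial C10 methyl group, placing the epoxide oxygen α at C8.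

**Step 13**
Reactants: 16 2-(trimethylsilyloxy)buta-1,3-diene
Product: 17 buta-1,3-dien-2-yl trifluoromethanesulfonate
Conditions: MeLi, THF, −78 → 0 °C; PhNTf2, −78 °C
Reagents that add atoms: N-phenylbis(trifluoromethanesulfonimide), O=S(=O)(N(c1ccccc1)S(=O)(=O)C(F)(F)F)C(F)(F)F
Why: Regiospecific generation of the cross-conjugated lithium enolate from the silyl enol ether and O-triflation give the dienyl triflate; no stereocentre is involved.

**Step 14**
Reactants: 15 methyl 8α,17-epoxy-13,14,15,16-tetranorlabd-11-en-19-oate; 17 buta-1,3-dien-2-yl trifluoromethanesulfonate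
Product: 19 methyl 8α,17-epoxylabda-13(16),14-dien-19-oate, via alkylborane 18 (not isolated)
Conditions: 9-borabicyclo[3.3.1]nonane, THF, 23 °C; then 17, PdCl2(dppf) (5 mol %), K3PO4 (aq), DMF, 50 °C
Reagents that add atoms: none
Why: Anti-Markovnikov hydroboration of the vinyl group followed by B-alkyl Suzuki–Miyaura coupling with the alkenyl triflate forges C12–C13 and delivers the 2-substituted buta-1,3-diene, leaving the epoxide, the ester and all stereocentres untouched.

**Step 15**
Reactants: 19 methyl 8α,17-epoxylabda-13(16),14-dien-19-oate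
Product: 20 labda-13(16),14-diene-8α,19-diol
Conditions: LiAlH4, THF, 0 → 65 °C
Reagents that add atoms: none
Why: LiAlH4 opens the spiro-epoxide by hydride attack at the primary carbon C17, so the C8–O bond is retained (8α-OH, 8β-CH3), and it reduces the C19 ester to the primary alcohol; the diene is inert to hydride.

**Step 16**
Reactants: 20 labda-13(16),14-diene-8α,19-diol; 21 (E)-4-acetoxycinnamic acid
Product: 22 8α-hydroxylabda-13(16),14-dien-19-yl (E)-4-acetoxycinnamate
Conditions: EDC·HCl, DMAP, CH2Cl2, 23 °C
Reagents that add atoms: none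
Why: Steglich-type carbodiimide esterification acylates the primary C19 hydroxyl selectively over the hindered tertiary C8 hydroxyl and keeps the (E) geometry of the cinnamate.

**Step 17**
Reactants: 22 8α-hydroxylabda-13(16),14-dien-19-yl (E)-4-acetoxycinnamate
Product: 23 8α-hydroxylabda-13(16),14-dien-19-yl p-hydroxycinnamate
Conditions: K2CO3 (0.2 equiv), MeOH, 0 °C
Reagents that add atoms: none
Why: Base-catalysed methanolysis (transesterification) cleaves the phenyl acetate much faster than the hindered neopentyl cinnamate, releasing the free phenol of the target.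

**Compound list**

1 | methyl 2-oxocyclohexane-1-carboxylate | COC(=O)C1CCCCC1=O | starting material
2 | methyl (S)-1-methyl-2-oxocyclohexane-1-carboxylate | C1CC[C@](C)(C(=O)OC)C(=O)C1 | intermediate
3 | methyl (1S,3RS)-1,3-dimethyl-2-oxocyclohexane-1-carboxylate | C1CC[C@](C)(C(=O)OC)C(=O)C1C | intermediate
4 | methyl (S)-1,3-dimethyl-2-{[(trifluoromethyl)sulfonyl]oxy}cyclohex-2-ene-1-carboxylate | C1CC[C@](C)(C(=O)OC)C(OS(=O)(=O)C(F)(F)F)=C1C | intermediate
5 | methyl (S)-2-(hydroxymethyl)-1,3-dimethylcyclohex-2-ene-1-carboxylate | C1CC[C@](C)(C(=O)OC)C(CO)=C1C | intermediate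
6 | methyl (S)-2-(acetoxymethyl)-1,3-dimethylcyclohex-2-ene-1-carboxylate | C1CC[C@](C)(C(=O)OC)C(COC(C)=O)=C1C | intermediate
7 | methyl 3-(trimethylsilyloxy)but-2-enoate | COC(=O)C=C(C)O[Si](C)(C)C | starting material
8 | 1-methoxy-1,3-bis(trimethylsilyloxy)buta-1,3-diene | COC(O[Si](C)(C)C)=CC(=C)O[Si](C)(C)C | intermediate
9 | methyl 5-[(6S)-6-(methoxycarbonyl)-2,6-dimethylcyclohex-1-en-1-yl]-3-oxopentanoate (uncyclised keto diester) | COC(=O)CC(=O)CCC1=C(C)CCC[C@]1(C)C(=O)OC | intermediate
10 | dimethyl 8-oxo-12,13,14,15,16,17-hexanorlabdane-11,19-dioate (4α-CH3, 4β-CO2Me, 5α-H, 9β-CO2Me, 10β-CH3) | COC(=O)[C@@H]1[C@@]2(C)CCC[C@](C)(C(=O)OC)[C@@H]2CCC1=O | intermediate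
11 | dimethyl 12,13,14,15,16-pentanorlabd-8(17)-ene-11,19-dioate | COC(=O)[C@@H]1[C@@]2(C)CCC[C@](C)(C(=O)OC)[C@@H]2CCC1=C | intermediate
12 | methyl 11-hydroxy-12,13,14,15,16-pentanorlabd-8(17)-en-19-oate | OC[C@@H]1[C@@]2(C)CCC[C@](C)(C(=O)OC)[C@@H]2CCC1=C | intermediate
13 | methyl 11-oxo-12,13,14,15,16-pentanorlabd-8(17)-en-19-oate | O=C[C@@H]1[C@@]2(C)CCC[C@](C)(C(=O)OC)[C@@H]2CCC1=C | intermediate
14 | methyl 13,14,15,16-tetranorlabda-8(17),11-dien-19-oate | C=C[C@@H]1[C@@]2(C)CCC[C@](C)(C(=O)OC)[C@@H]2CCC1=C | intermediate
15 | methyl 8α,17-epoxy-13,14,15,16-tetranorlabd-11-en-19-oate | C=C[C@@H]1[C@@]2(C)CCC[C@](C)(C(=O)OC)[C@@H]2CC[C@@]1(C3)O3 | intermediate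
16 | 2-(trimethylsilyloxy)buta-1,3-diene | C=CC(=C)O[Si](C)(C)C | starting material
17 | buta-1,3-dien-2-yl trifluoromethanesulfonate | C=CC(=C)OS(=O)(=O)C(F)(F)F | intermediate
18 | methyl 12-(9-borabicyclo[3.3.1]nonan-9-yl)-8α,17-epoxy-13,14,15,16-tetranorlabdan-19-oate (alkylborane) | C(C[C@@H]1[C@@]2(C)CCC[C@](C)(C(=O)OC)[C@@H]2CC[C@@]1(C3)O3)B4C5CCCC4CCC5 | intermediate
19 | methyl 8α,17-epoxylabda-13(16),14-dien-19-oate | C=CC(=C)CC[C@@H]1[C@@]2(C)CCC[C@](C)(C(=O)OC)[C@@H]2CC[C@@]1(C3)O3 | intermediate
20 | labda-13(16),14-diene-8α,19-diol | C=CC(=C)CC[C@@H]1[C@@]2(C)CCC[C@](C)(CO)[C@@H]2CC[C@@]1(C)O | intermediate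
21 | (E)-4-acetoxycinnamic acid | CC(=O)Oc1ccc(/C=C/C(=O)O)cc1 | starting material
22 | 8α-hydroxylabda-13(16),14-dien-19-yl (E)-4-acetoxycinnamate | C=CC(=C)CC[C@@H]1[C@@]2(C)CCC[C@](C)(COC(=O)/C=C/c3ccc(OC(C)=O)cc3)[C@@H]2CC[C@@]1(C)O | intermediate
23 | 8α-hydroxylabda-13(16),14-dien-19-yl p-hydroxycinnamate | C=CC(=C)CC[C@@H]1[C@@]2(C)CCC[C@](C)(COC(=O)/C=C/c3ccc(O)cc3)[C@@H]2CC[C@@]1(C)O | target

**Step count**

Total step count: 17. Longest linear sequence: 15 steps (steps 1–5, 7–12 and 14–17; steps 6 and 13 make the two side reagents).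

**Steps most likely to fail**

Step 7 (Proposed new method). The two Lewis-acid events may not telescope: the diene may be desilylated or O-alkylated before the C6–C7 bond forms, the allyl cation may be attacked at its tertiary terminus, or the C10 cation may close with poor facial discrimination relative to C4 or be intercepted by the C19 ester. The fallback separates the two bond formations with known reactions. It sets out from 5, which is converted with CBr4 and PPh3 (Appel reaction) into methyl (S)-2-(bromomethyl)-1,3-dimethylcyclohex-2-ene-1-carboxylate F1. The dilithio dianion of methyl acetoacetate (LiN(iPr)2, 2 equiv, THF, 0 °C) is alkylated at its γ-carbon by F1 to give 9, now isolated. Treatment of 9 with SnCl4 in wet CH2Cl2 (0 → 23 °C), the established β-keto ester cation–olefin cyclisation, should then close ring B, and the route is rejoined at 10.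

Step 8. The acidic β-keto ester may be turned into an unreactive zinc or titanium enolate, or the hindered C8 carbonyl may be methylenated too slowly. The fallback builds C17 by cross-coupling instead of carbonyl olefination and sets out from 10. NaH and PhNTf2 give dimethyl 8-(trifluoromethylsulfonyloxy)-12,13,14,15,16,17-hexanorlabd-8-ene-11,19-dioate F2. Kumada coupling of F2 with Me3SiCH2MgCl (Pd(PPh3)4, THF) gives the allylsilane dimethyl 17-(trimethylsilyl)-12,13,14,15,16-pentanorlabd-8-ene-11,19-dioate F3. Protodesilylation of F3 with allylic transposition (Bu4NF, wet THF) should put the proton on C9 and leave the exocyclic C8=C17 alkene, and the route is rejoined at 11.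

Step 14. Transfer of the primary alkyl group from boron to palladium may be slow next to the congested C9, and the volatile dienyl triflate may polymerise or the borane may undergo protodeboronation before coupling. The fallback makes the C12–C13 bond with the polarity reversed and sets out from 15. Hydroboration–oxidation (9-borabicyclo[3.3.1]nonane; then NaOH, H2O2) gives methyl 8α,17-epoxy-12-hydroxy-13,14,15,16-tetranorlabdan-19-oate F4. TsCl and pyridine give methyl 8α,17-epoxy-12-(4-methylphenylsulfonyloxy)-13,14,15,16-tetranorlabdan-19-oate F5. Copper-catalysed coupling of F5 with CH2=C(MgCl)CH=CH2 (from 2-chlorobuta-1,3-diene and Mg; Li2CuCl4 cat., THF, −20 °C) should give the diene, and the route is rejoined at 19; no free C8 hydroxyl is present, so ether formation onto C12 cannot compete.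

**Further compounds**

F1 | step 7 | methyl (S)-2-(bromomethyl)-1,3-dimethylcyclohex-2-ene-1-carboxylate | C1CC[C@](C)(C(=O)OC)C(CBr)=C1C
F2 | step 8 | dimethyl 8-(trifluoromethylsulfonyloxy)-12,13,14,15,16,17-hexanorlabd-8-ene-11,19-dioate | COC(=O)C1[C@@]2(C)CCC[C@](C)(C(=O)OC)[C@@H]2CCC=1OS(=O)(=O)C(F)(F)F
F3 | step 8 | dimethyl 17-(trimethylsilyl)-12,13,14,15,16-pentanorlabd-8-ene-11,19-dioate | COC(=O)C1[C@@]2(C)CCC[C@](C)(C(=O)OC)[C@@H]2CCC=1C[Si](C)(C)C
F4 | step 14 | methyl 8α,17-epoxy-12-hydroxy-13,14,15,16-tetranorlabdan-19-oate | OCC[C@@H]1[C@@]2(C)CCC[C@](C)(C(=O)OC)[C@@H]2CC[C@@]1(C3)O3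
F5 | step 14 | methyl 8α,17-epoxy-12-(4-methylphenylsulfonyloxy)-13,14,15,16-tetranorlabdan-19-oate | Cc1ccc(cc1)S(=O)(=O)OCC[C@@H]2[C@@]3(C)CCC[C@](C)(C(=O)OC)[C@@H]3CC[C@@]2(C4)O4
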